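**Strategy.** Everything rests on cutting the 2,2-dimethyl-2H-pyran ring fused to ring B at C-4–C-4a and C-3–C-2. The ether oxygen on C-2′ of ring B, once it carries an isopropenyl group, becomes an aryl oxocarbenium ion whose only free ortho carbon is C-3′, the CH between O-2′ and O-4′; this O–C-2′–C-3′ array is the feature exploited. A cationic [4+2] annulation with ethyl vinyl ether forms both bonds, closes the pyran and, after loss of ethanol, gives the chromene in one operation from an open-chain aryl isopropenyl ether. The chromenylacetic acid is then benzylated on an Evans auxiliary (C-3, R), formylated by directed lithiation and closed to the chroman by Mitsunobu etherification.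

Key step: step 4

Remark: the SMILES is read as the (3R)-isoflavan (ring B on chroman C-3; C-1′ attached to C-3, O-2′ the pyran oxygen, O-4′ the free hydroxyl), and 2,4-dihydroxy-6-methoxybenzaldehyde 15 is taken to be a catalogue compound.

Step 1
Reactants: 1 2,4-dihydroxyphenylacetic acid
Product: 2 6-hydroxybenzofuran-2(3H)-one
Conditions: p-TsOH·H2O (5 mol%), toluene, reflux, azeotropic removal of water
Reagents that add atoms: none
Why: Acid-catalysed lactonisation (intramolecular Fischer esterification) should tie the ortho hydroxyl into the five-membered aryl lactone and leave the para hydroxyl as the only free phenol.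

Step 2
Reactants: 2 6-hydroxybenzofuran-2(3H)-one
Product: 4 methyl 2-[2-hydroxy-4-(triisopropylsilyloxy)phenyl]acetate, via silylated lactone 3 (not isolated)
Conditions: i-Pr3SiCl (1.05 equiv), imidazole (2.5 equiv), CH2Cl2, 0 °C to rt; then MeOH (excess), DMAP (10 mol%), rt
Reagents that add atoms: triisopropylsilyl chloride, CC(C)[Si](Cl)(C(C)C)C(C)C; methanol, CO
Why: Silylation of the single free phenol followed by nucleophile-catalysed methanolysis of the activated aryl lactone (transesterification) should release only the ortho hydroxyl, so the two ring B oxygens are differentiated without a selective protection.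

Step 3
Reactants: 4 methyl 2-[2-hydroxy-4-(triisopropylsilyloxy)phenyl]acetate; 5 isopropenylboronic acid pinacol ester
Product: 6 methyl 2-[2-(prop-1-en-2-yloxy)-4-(triisopropylsilyloxy)phenyl]acetate
Conditions: Cu(OAc)2 (2 equiv), pyridine (4 equiv), 4 Å molecular sieves, CH2Cl2, rt, dry air
Reagents that add atoms: none
Why: Chan–Lam oxidative C–O coupling of a phenol with an alkenylboronate should give the aryl isopropenyl ether under nearly neutral conditions that spare the ester and the silyl ether.

Step 4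
Reactants: 6 methyl 2-[2-(prop-1-en-2-yloxy)-4-(triisopropylsilyloxy)phenyl]acetate; 7 ethyl vinyl ether
Product: 10 methyl 2-[2,2-dimethyl-5-(triisopropylsilyloxy)-2H-chromen-8-yl]acetate, via tertiary α-chloro ether 8 (not isolated), via 4-ethoxychroman 9 (not isolated)
Conditions: HCl (1.0 M in Et2O, 1.05 equiv), CH2Cl2, −78 °C; then ethyl vinyl ether (1.5 equiv, slow addition), SnCl4 (0.5 equiv), −78 °C to 23 °C
Reagents that add atoms: none
Why: Proposed new method: HCl should add to the enol ether of 6 to give the tertiary α-chloro ether 8, which SnCl4 ionises to the aryl oxocarbenium ion ArO+=CMe2; the CH2 terminus of ethyl vinyl ether adds to it (Prins/Mukaiyama-type step, forming the pyran C-3–C-2 bond) and the resulting ethoxycarbenium ion is captured by the arene carbon (Friedel–Crafts step, forming the C-4–C-4a bond) to give 4-ethoxychroman 9, from which acid removes ethanol through the doubly oxygen-stabilised benzylic cation to leave the 3,4-alkene. The closest known reaction types are the oxa-Povarov reaction (formal [4+2] cycloaddition of aryl oxocarbenium ions with alkenes) and the Lewis-acid addition of α-halo ethers to vinyl ethers; a ketone-derived aryl oxocarbenium ion combined with a vinyl ether and in situ elimination to a 2H-chromene has not been shown. The pyran ring closes in the Friedel–Crafts event by 6-exo-trig attack of the arene carbon on the exocyclic C=O+ bond of the ethoxycarbenium ion. No stereocentre survives, because the C-4 centre of 9 is destroyed on elimination. The step needs regioselective ring closure and ionisation toward the aryloxy carbenium ion: the first is secured because the other ortho position of the ether oxygen carries the CH2CO2Me chain and the remaining one is activated by both flanking oxygens, the second because the enol ether precursor has no alkoxy group that could leave in place of chloride. Oligomerisation of the vinyl ether should be held back by the fast intramolecular arene trap and the low temperature.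

Step 5
Reactants: 10 methyl 2-[2,2-dimethyl-5-(triisopropylsilyloxy)-2H-chromen-8-yl]acetate
Product: 11 2-[2,2-dimethyl-5-(triisopropylsilyloxy)-2H-chromen-8-yl]acetic acid
Conditions: LiOH·H2O (2 equiv), THF/MeOH/H2O, 0 °C; then 1 M HCl to pH 4
Reagents that add atoms: lithium hydroxide, [Li+].[OH-]
Why: Saponification of the unhindered methyl ester should be fast at 0 °C, while the hindered aryl triisopropylsilyl ether and the base-stable chromene are retained.

Step 6
Reactants: 11 2-[2,2-dimethyl-5-(triisopropylsilyloxy)-2H-chromen-8-yl]acetic acid; 12 (R)-4-benzyloxazolidin-2-one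
Product: 14 (R)-4-benzyl-3-{2-[2,2-dimethyl-5-(triisopropylsilyloxy)-2H-chromen-8-yl]acetyl}oxazolidin-2-one, via mixed pivalic anhydride 13 (not isolated)
Conditions: t-BuCOCl (1.1 equiv), Et3N (2.5 equiv), THF, −20 °C; then 12 (1.1 equiv), LiCl (1.2 equiv), −20 °C to rt
Reagents that add atoms: none
Why: N-Acylation of the oxazolidinone through the mixed pivalic anhydride (LiCl/Et3N variant of the Evans acylation) should occur at the less hindered arylacetyl carbonyl without strong base.

Step 7
Reactants: 15 2,4-dihydroxy-6-methoxybenzaldehyde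
Product: 16 2-methoxy-4,6-bis(methoxymethoxy)benzaldehyde
Conditions: MeOCH2Cl (3 equiv), i-Pr2NEt (4 equiv), DMF, 0 °C to 40 °C
Reagents that add atoms: chloromethyl methyl ether, COCCl
Why: Base-mediated O-alkylation (Williamson-type acetal formation) of both phenols, the chelated ortho one needing excess reagent and mild warming, installs groups that later direct lithiation and are removed by acid.

Step 8
Reactants: 16 2-methoxy-4,6-bis(methoxymethoxy)benzaldehyde
Product: 17 [2-methoxy-4,6-bis(methoxymethoxy)phenyl]methanol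
Conditions: NaBH4 (1 equiv), MeOH/THF, 0 °C
Reagents that add atoms: none
Why: Borohydride reduction of the aryl aldehyde should give the benzylic alcohol without affecting the acetals.

Step 9
Reactants: 17 [2-methoxy-4,6-bis(methoxymethoxy)phenyl]methanol
Product: 19 2-(bromomethyl)-1-methoxy-3,5-bis(methoxymethoxy)benzene, via benzylic mesylate 18 (not isolated)
Conditions: MeSO2Cl (1.2 equiv), Et3N (1.5 equiv), THF, −20 °C; then LiBr (3 equiv), −20 °C to 0 °C; cold filtered solution used at once
Reagents that add atoms: lithium bromide, [Li+].[Br-]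
Why: Mesylation and in situ displacement by bromide (Finkelstein-type substitution) should give the benzylic bromide under non-acidic conditions; it is kept cold and not stored because the trioxygenated ring makes it ionise readily.

Step 10
Reactants: 14 (R)-4-benzyl-3-{2-[2,2-dimethyl-5-(triisopropylsilyloxy)-2H-chromen-8-yl]acetyl}oxazolidin-2-one; 19 2-(bromomethyl)-1-methoxy-3,5-bis(methoxymethoxy)benzene
Product: 21 (R)-4-benzyl-3-{(2R)-2-[2,2-dimethyl-5-(triisopropylsilyloxy)-2H-chromen-8-yl]-3-[2-methoxy-4,6-bis(methoxymethoxy)phenyl]propanoyl}oxazolidin-2-one, via sodium Z-enolate 20 (not isolated)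
Conditions: NaN(SiMe3)2 (1.05 equiv), THF, −78 °C; then 19 (1.3 equiv in THF), −78 °C to −40 °C
Reagents that add atoms: none
Why: Evans asymmetric alkylation: the chelated (Z)-sodium enolate 20 should be benzylated on the face opposite the benzyl group of the (R)-auxiliary, which sets the α-carbon (the future chroman C-3) as R.

Step 11
Reactants: 21 (R)-4-benzyl-3-{(2R)-2-[2,2-dimethyl-5-(triisopropylsilyloxy)-2H-chromen-8-yl]-3-[2-methoxy-4,6-bis(methoxymethoxy)phenyl]propanoyl}oxazolidin-2-one
Product: 22 (2R)-2-[2,2-dimethyl-5-(triisopropylsilyloxy)-2H-chromen-8-yl]-3-[2-methoxy-4,6-bis(methoxymethoxy)phenyl]propan-1-ol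
Conditions: LiBH4 (2 equiv), H2O (1 equiv), Et2O/THF, 0 °C
Reagents that add atoms: none
Why: Reductive removal of the auxiliary (hydride attack at the exocyclic imide carbonyl) should give the primary alcohol without touching the stereocentre, the chromene or the protecting groups.

Step 12
Reactants: 22 (2R)-2-[2,2-dimethyl-5-(triisopropylsilyloxy)-2H-chromen-8-yl]-3-[2-methoxy-4,6-bis(methoxymethoxy)phenyl]propan-1-ol
Product: 24 3-{(2R)-2-[2,2-dimethyl-5-(triisopropylsilyloxy)-2H-chromen-8-yl]-3-hydroxypropyl}-4-methoxy-2,6-bis(methoxymethoxy)benzaldehyde, via dilithio species 23 (not isolated)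
Conditions: n-BuLi (2.3 equiv), THF, 0 °C; then DMF (5 equiv), −78 °C to rt; H2O
Reagents that add atoms: N,N-dimethylformamide, CN(C)C=O
Why: Directed ortho-metalation: after deprotonation of the alcohol, n-BuLi should lithiate the ring A CH flanked by the two methoxymethoxy groups (cooperative coordination, most acidic site) in preference to the CH between OMOM and OMe, and formylation with DMF places the aldehyde carbon at the future C-8.

Step 13
Reactants: 24 3-{(2R)-2-[2,2-dimethyl-5-(triisopropylsilyloxy)-2H-chromen-8-yl]-3-hydroxypropyl}-4-methoxy-2,6-bis(methoxymethoxy)benzaldehyde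
Product: 25 3-{(2R)-2-[2,2-dimethyl-5-(triisopropylsilyloxy)-2H-chromen-8-yl]-3-hydroxypropyl}-2,6-dihydroxy-4-methoxybenzaldehyde
Conditions: HCl (1 M) in MeOH/THF, 23 °C
Reagents that add atoms: none
Why: Acid-catalysed acetal exchange should remove both methoxymethyl groups, which are activated by the ortho formyl group, under conditions mild enough for the aryl silyl ether and the chromene.

Step 14
Reactants: 25 3-{(2R)-2-[2,2-dimethyl-5-(triisopropylsilyloxy)-2H-chromen-8-yl]-3-hydroxypropyl}-2,6-dihydroxy-4-methoxybenzaldehyde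
Product: 26 (3R)-3-[2,2-dimethyl-5-(triisopropylsilyloxy)-2H-chromen-8-yl]-7-hydroxy-5-methoxychroman-8-carbaldehyde
Conditions: PPh3 (1.5 equiv), DIAD (1.5 equiv), THF (0.01 M), 0 °C to rt
Reagents that add atoms: none
Why: Intramolecular Mitsunobu etherification: the acidic phenol ortho to the side chain should displace the activated primary alcohol in a 6-exo-tet closure to the chroman, the other phenol cannot reach, and C-3 is not a reacting centre so its R configuration is kept.

Step 15
Reactants: 26 (3R)-3-[2,2-dimethyl-5-(triisopropylsilyloxy)-2H-chromen-8-yl]-7-hydroxy-5-methoxychroman-8-carbaldehyde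
Product: 27 (3R)-7-hydroxy-3-(5-hydroxy-2,2-dimethyl-2H-chromen-8-yl)-5-methoxychroman-8-carbaldehyde
Conditions: Bu4NF (1.1 equiv), AcOH (1.1 equiv), THF, 0 °C
Reagents that add atoms: none
Why: Buffered fluoride cleavage of the aryl silyl ether should release the last phenol without affecting the aldehyde, the chromene or the stereocentre.

**Compound list**

1 | 2,4-dihydroxyphenylacetic acid | OC(=O)Cc1ccc(O)cc1O | starting material
2 | 6-hydroxybenzofuran-2(3H)-one | O=C1Cc2ccc(O)cc2O1 | intermediate
3 | 6-(triisopropylsilyloxy)benzofuran-2(3H)-one | O=C1Cc2ccc(O[Si](C(C)C)(C(C)C)C(C)C)cc2O1 | intermediate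
4 | methyl 2-[2-hydroxy-4-(triisopropylsilyloxy)phenyl]acetate | COC(=O)Cc1ccc(O[Si](C(C)C)(C(C)C)C(C)C)cc1O | intermediate
5 | isopropenylboronic acid pinacol ester | CC(=C)B1OC(C)(C)C(C)(C)O1 | starting material
6 | methyl 2-[2-(prop-1-en-2-yloxy)-4-(triisopropylsilyloxy)phenyl]acetate | COC(=O)Cc1ccc(O[Si](C(C)C)(C(C)C)C(C)C)cc1OC(C)=C | intermediate
7 | ethyl vinyl ether | C=COCC | starting material
8 | methyl 2-[2-(2-chloropropan-2-yloxy)-4-(triisopropylsilyloxy)phenyl]acetate | COC(=O)Cc1ccc(O[Si](C(C)C)(C(C)C)C(C)C)cc1OC(C)(C)Cl | intermediate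
9 | methyl 2-[4-ethoxy-2,2-dimethyl-5-(triisopropylsilyloxy)chroman-8-yl]acetate (racemic at C-4) | COC(=O)Cc1ccc(O[Si](C(C)C)(C(C)C)C(C)C)c2c1OC(C)(C)CC2OCC | intermediate
10 | methyl 2-[2,2-dimethyl-5-(triisopropylsilyloxy)-2H-chromen-8-yl]acetate | COC(=O)Cc1ccc(O[Si](C(C)C)(C(C)C)C(C)C)c2c1OC(C)(C)C=C2 | intermediate
11 | 2-[2,2-dimethyl-5-(triisopropylsilyloxy)-2H-chromen-8-yl]acetic acid | OC(=O)Cc1ccc(O[Si](C(C)C)(C(C)C)C(C)C)c2c1OC(C)(C)C=C2 | intermediate
12 | (R)-4-benzyloxazolidin-2-one | O=C1N[C@H](Cc2ccccc2)CO1 | starting material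
13 | 2-[2,2-dimethyl-5-(triisopropylsilyloxy)-2H-chromen-8-yl]acetic pivalic anhydride | CC(C)(C)C(=O)OC(=O)Cc1ccc(O[Si](C(C)C)(C(C)C)C(C)C)c2c1OC(C)(C)C=C2 | intermediate
14 | (R)-4-benzyl-3-{2-[2,2-dimethyl-5-(triisopropylsilyloxy)-2H-chromen-8-yl]acetyl}oxazolidin-2-one | O=C(Cc1ccc(O[Si](C(C)C)(C(C)C)C(C)C)c2c1OC(C)(C)C=C2)N1[C@H](Cc2ccccc2)COC1=O | intermediate
15 | 2,4-dihydroxy-6-methoxybenzaldehyde | COc1cc(O)cc(O)c1C=O | starting material
16 | 2-methoxy-4,6-bis(methoxymethoxy)benzaldehyde | COCOc1cc(OC)c(C=O)c(OCOC)c1 | intermediate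
17 | [2-methoxy-4,6-bis(methoxymethoxy)phenyl]methanol | COCOc1cc(OC)c(CO)c(OCOC)c1 | intermediate
18 | 2-methoxy-4,6-bis(methoxymethoxy)benzyl methanesulfonate | COCOc1cc(OC)c(COS(C)(=O)=O)c(OCOC)c1 | intermediate
19 | 2-(bromomethyl)-1-methoxy-3,5-bis(methoxymethoxy)benzene | COCOc1cc(OC)c(CBr)c(OCOC)c1 | intermediate
20 | sodium (Z)-enolate of 14 | [Na+].[O-]/C(=C\c1ccc(O[Si](C(C)C)(C(C)C)C(C)C)c2c1OC(C)(C)C=C2)N1[C@H](Cc2ccccc2)COC1=O | intermediate
21 | (R)-4-benzyl-3-{(2R)-2-[2,2-dimethyl-5-(triisopropylsilyloxy)-2H-chromen-8-yl]-3-[2-methoxy-4,6-bis(methoxymethoxy)phenyl]propanoyl}oxazolidin-2-one | COCOc1cc(OC)c(C[C@H](c2ccc(O[Si](C(C)C)(C(C)C)C(C)C)c3c2OC(C)(C)C=C3)C(=O)N2[C@H](Cc3ccccc3)COC2=O)c(OCOC)c1 | intermediate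
22 | (2R)-2-[2,2-dimethyl-5-(triisopropylsilyloxy)-2H-chromen-8-yl]-3-[2-methoxy-4,6-bis(methoxymethoxy)phenyl]propan-1-ol | COCOc1cc(OC)c(C[C@H](c2ccc(O[Si](C(C)C)(C(C)C)C(C)C)c3c2OC(C)(C)C=C3)CO)c(OCOC)c1 | intermediate
23 | dilithio derivative of 22 (lithium alkoxide; aryllithium at the CH between the two methoxymethoxy groups) | [Li]c1c(OCOC)cc(OC)c(C[C@H](c2ccc(O[Si](C(C)C)(C(C)C)C(C)C)c3c2OC(C)(C)C=C3)CO[Li])c1OCOC | intermediate
24 | 3-{(2R)-2-[2,2-dimethyl-5-(triisopropylsilyloxy)-2H-chromen-8-yl]-3-hydroxypropyl}-4-methoxy-2,6-bis(methoxymethoxy)benzaldehyde | O=Cc1c(OCOC)cc(OC)c(C[C@H](c2ccc(O[Si](C(C)C)(C(C)C)C(C)C)c3c2OC(C)(C)C=C3)CO)c1OCOC | intermediate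
25 | 3-{(2R)-2-[2,2-dimethyl-5-(triisopropylsilyloxy)-2H-chromen-8-yl]-3-hydroxypropyl}-2,6-dihydroxy-4-methoxybenzaldehyde | O=Cc1c(O)cc(OC)c(C[C@H](c2ccc(O[Si](C(C)C)(C(C)C)C(C)C)c3c2OC(C)(C)C=C3)CO)c1O | intermediate
26 | (3R)-3-[2,2-dimethyl-5-(triisopropylsilyloxy)-2H-chromen-8-yl]-7-hydroxy-5-methoxychroman-8-carbaldehyde | COc1cc(O)c(C=O)c2c1C[C@H](c1ccc(O[Si](C(C)C)(C(C)C)C(C)C)c3c1OC(C)(C)C=C3)CO2 | intermediate
27 | (3R)-7-hydroxy-3-(5-hydroxy-2,2-dimethyl-2H-chromen-8-yl)-5-methoxychroman-8-carbaldehyde (CNP0272344.1) | COc1cc(O)c(C=O)c2c1C[C@H](c1ccc(O)c3c1OC(C)(C)C=C3)CO2 | target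

**Step count.** Total: 15 steps. Longest linear sequence: 12 steps (steps 1 to 6, then 10 to 15); the ring A branch is steps 7 to 9.

**Steps most likely to fail**

Step 4 (proposed new method). The cationic sequence may leave the intended path: the vinyl ether may oligomerise, the enol ether may condense with itself before the cross addition, or the acid may dimerise the chromene once it has formed. The fallback uses known chemistry and sets out from phenol 4. O-Alkylation with 3-chloro-3-methylbut-1-yne (DBU, CuCl2 cat., MeCN, 0 °C) would give methyl 2-[2-(2-methylbut-3-yn-2-yloxy)-4-(triisopropylsilyloxy)phenyl]acetate F1. Heating F1 (xylene, 140 °C) should bring about aromatic propargyl Claisen rearrangement to the only free ortho carbon, 1,5-hydrogen shift and oxa-6π electrocyclisation, which comes back to the route at 10.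

Step 12. Lithiation may not stay at the intended site: the ring A CH between OMOM and OMe may be metalated in competition, or n-BuLi may add across the styrene-like chromene alkene. The fallback fixes the site by an early halogenation and a late halogen–lithium exchange and sets out from alcohol 17. Directed lithiation of 17 (n-BuLi, 2.2 equiv, THF, 0 °C) and quenching with 1,2-dibromotetrachloroethane would give [3-bromo-6-methoxy-2,4-bis(methoxymethoxy)phenyl]methanol F2. Appel bromination (CBr4, PPh3, CH2Cl2, −20 °C) would give 2-bromo-4-(bromomethyl)-5-methoxy-1,3-bis(methoxymethoxy)benzene F3. Alkylation of enolate 20 with F3 under the conditions of step 10 would give (R)-4-benzyl-3-{(2R)-3-[3-bromo-6-methoxy-2,4-bis(methoxymethoxy)phenyl]-2-[2,2-dimethyl-5-(triisopropylsilyloxy)-2H-chromen-8-yl]propanoyl}oxazolidin-2-one F4, and LiBH4 reduction would give (2R)-3-[3-bromo-6-methoxy-2,4-bis(methoxymethoxy)phenyl]-2-[2,2-dimethyl-5-(triisopropylsilyloxy)-2H-chromen-8-yl]propan-1-ol F5. Bromine–lithium exchange on F5 (n-BuLi, 2.2 equiv, THF, −78 °C) and DMF comes back to the route at 24.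

Step 10. The electron-rich benzylic bromide 19 may ionise and condense with itself before C-alkylation, and excess base may erode the new stereocentre. The fallback avoids a benzylic halide and an auxiliary and sets out from acid 11 and aldehyde 16. Perkin condensation (Ac2O, Et3N, 100 °C) would give (E)-2-[2,2-dimethyl-5-(triisopropylsilyloxy)-2H-chromen-8-yl]-3-[2-methoxy-4,6-bis(methoxymethoxy)phenyl]prop-2-enoic acid F6. Carboxylate-directed asymmetric hydrogenation of F6 with the spiro phosphine–oxazoline complex [Ir(cod)(SIPHOX)]BArF (the enantiomer that delivers the R acid; H2 6 atm, Et3N, MeOH) would give (2R)-2-[2,2-dimethyl-5-(triisopropylsilyloxy)-2H-chromen-8-yl]-3-[2-methoxy-4,6-bis(methoxymethoxy)phenyl]propanoic acid F7. The chromene alkene is expected to be reduced much more slowly than the acrylic acid, and this would need to be confirmed. Reduction of F7 with LiAlH4 (THF, 0 °C) comes back to the route at 22.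

Further compounds
F1 | step 4 | methyl 2-[2-(2-methylbut-3-yn-2-yloxy)-4-(triisopropylsilyloxy)phenyl]acetate | COC(=O)Cc1ccc(O[Si](C(C)C)(C(C)C)C(C)C)cc1OC(C)(C)C#C
F2 | step 12 | [3-bromo-6-methoxy-2,4-bis(methoxymethoxy)phenyl]methanol | COCOc1cc(OC)c(CO)c(OCOC)c1Br
F3 | step 12 | 2-bromo-4-(bromomethyl)-5-methoxy-1,3-bis(methoxymethoxy)benzene | COCOc1cc(OC)c(CBr)c(OCOC)c1Br
F4 | step 12 | (R)-4-benzyl-3-{(2R)-3-[3-bromo-6-methoxy-2,4-bis(methoxymethoxy)phenyl]-2-[2,2-dimethyl-5-(triisopropylsilyloxy)-2H-chromen-8-yl]propanoyl}oxazolidin-2-one | COCOc1cc(OC)c(C[C@H](c2ccc(O[Si](C(C)C)(C(C)C)C(C)C)c3c2OC(C)(C)C=C3)C(=O)N2[C@H](Cc3ccccc3)COC2=O)c(OCOC)c1Br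
F5 | step 12 | (2R)-3-[3-bromo-6-methoxy-2,4-bis(methoxymethoxy)phenyl]-2-[2,2-dimethyl-5-(triisopropylsilyloxy)-2H-chromen-8-yl]propan-1-ol | COCOc1cc(OC)c(C[C@H](c2ccc(O[Si](C(C)C)(C(C)C)C(C)C)c3c2OC(C)(C)C=C3)CO)c(OCOC)c1Br
F6 | step 10 | (E)-2-[2,2-dimethyl-5-(triisopropylsilyloxy)-2H-chromen-8-yl]-3-[2-methoxy-4,6-bis(methoxymethoxy)phenyl]prop-2-enoic acid | OC(=O)/C(=C/c1c(OC)cc(OCOC)cc1OCOC)c1ccc(O[Si](C(C)C)(C(C)C)C(C)C)c2c1OC(C)(C)C=C2
F7 | step 10 | (2R)-2-[2,2-dimethyl-5-(triisopropylsilyloxy)-2H-chromen-8-yl]-3-[2-methoxy-4,6-bis(methoxymethoxy)phenyl]propanoic acid | COCOc1cc(OC)c(C[C@H](c2ccc(O[Si](C(C)C)(C(C)C)C(C)C)c3c2OC(C)(C)C=C3)C(O)=O)c(OCOC)c1
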